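**Retrosynthetic overview**
1. The acetate goes onto the 4'-OH and the 3'-O-MOM group comes off last. The prenyl group is cut from C4 of ring A (aryllithium between the two OMe groups plus prenyl bromide).
2. The CH2–CH2 bridge comes from a stilbene by hydrogenation, which also frees the 4'-OH from its benzyl ether. The stilbene comes from a β-hydroxy acid by loss of CO2 and H2O.
3. Key C–C bond: aldol addition of the dianion of (3,5-dimethoxyphenyl)acetic acid to 4-(benzyloxy)-2-methoxy-3-(methoxymethoxy)benzaldehyde.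
4. That aldehyde comes from 2,3,4-trihydroxybenzaldehyde by three successive regioselective O-alkylations (4-O, then 3-O, then 2-O).
5. No ring is formed: ring A and ring B are both bought in as benzene derivatives.

Assumption: the target has no stereocentre, and its only C=C carries two identical methyl groups, so it is achiral and needs no enantiocontrol.

**Step 1**
Reactants: 1 2,3,4-trihydroxybenzaldehyde
Product: 2 4-(benzyloxy)-2,3-dihydroxybenzaldehyde
Conditions: BnBr (1.0 equiv), NaHCO3 (1.5 equiv), DMF, N2, 40 °C, 20 h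
Reagents that add atoms: benzyl bromide, BrCc1ccccc1
Why: Weak-base Williamson etherification, in which NaHCO3 ionises only the 4-OH (para to the formyl group, hence most acidic, and not held in the OH···O=CH hydrogen bond), so the single equivalent of BnBr reacts there.

**Step 2**
Reactants: 2 4-(benzyloxy)-2,3-dihydroxybenzaldehyde
Product: 4 4-(benzyloxy)-2-hydroxy-3-(methoxymethoxy)benzaldehyde, via disodium catecholate 3 (not isolated)
Conditions: NaH (2.1 equiv), DMF, 0 °C; MOMCl (1.0 equiv), 0 °C; aq NH4Cl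
Reagents that add atoms: chloromethyl methyl ether, COCCl
Why: Regioselective O-alkylation of a catecholate dianion, in which the 2-oxide of 3 is delocalised into and sodium-chelated by the formyl group, so the more basic, unconjugated 3-oxide takes the one equivalent of MOMCl.

**Step 3**
Reactants: 4 4-(benzyloxy)-2-hydroxy-3-(methoxymethoxy)benzaldehyde
Product: 5 4-(benzyloxy)-2-methoxy-3-(methoxymethoxy)benzaldehyde
Conditions: MeI (2 equiv), K2CO3 (2 equiv), DMF, 40 °C
Reagents that add atoms: iodomethane, CI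
Why: Williamson methylation of the only remaining phenol, where K2CO3 in warm DMF breaks the chelate and leaves the benzyl ether, MOM acetal and aldehyde untouched.

**Step 4**
Reactants: 5 4-(benzyloxy)-2-methoxy-3-(methoxymethoxy)benzaldehyde; 6 (3,5-dimethoxyphenyl)acetic acid
Product: 8 3-[4-(benzyloxy)-2-methoxy-3-(methoxymethoxy)phenyl]-2-(3,5-dimethoxyphenyl)-3-hydroxypropanoic acid (racemic syn/anti mixture), via dilithium enediolate 7 (not isolated)
Conditions: 6 (1.05 equiv), LDA (2.2 equiv), THF, −78 to 0 °C; then 5, −78 °C, 2 h; cold 1 M HCl to pH 3–4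
Reagents that add atoms: none
Why: Ivanov-type intermolecular aldol addition, in which the acid dianion 7 cannot self-condense and adds to the non-enolisable aldehyde 5 to join the two future bridge carbons; the two new stereocentres form as a racemic syn/anti mixture, which does not matter because step 5 erases both.

**Step 5**
Reactants: 8 3-[4-(benzyloxy)-2-methoxy-3-(methoxymethoxy)phenyl]-2-(3,5-dimethoxyphenyl)-3-hydroxypropanoic acid
Product: 10 1-(benzyloxy)-4-[(E)-2-(3,5-dimethoxyphenyl)ethenyl]-3-methoxy-2-(methoxymethoxy)benzene (E major, any Z isomer carried along), via oxyphosphonium carboxylate betaine 9 (not isolated)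
Conditions: PPh3 (1.3 equiv), DIAD (1.3 equiv), THF, 0 °C to rt, then 50 °C, 1 h
Reagents that add atoms: none
Why: Mitsunobu-type decarboxylative dehydration (Grob-type fragmentation), in which the benzylic OH is activated as the oxyphosphonium ion 9 and leaves with help from the ortho/para alkoxy groups of ring B and loss of CO2 from the neighbouring carboxylate, all under neutral conditions that spare the MOM and benzyl groups.

**Step 6**
Reactants: 10 1-(benzyloxy)-4-[(E)-2-(3,5-dimethoxyphenyl)ethenyl]-3-methoxy-2-(methoxymethoxy)benzene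
Product: 11 4-[2-(3,5-dimethoxyphenyl)ethyl]-3-methoxy-2-(methoxymethoxy)phenol
Conditions: H2 (1 atm), 10% Pd/C, EtOAc–EtOH, rt
Reagents that add atoms: none
Why: Catalytic hydrogenation saturates either stilbene isomer and hydrogenolyses the O-benzyl group in one operation, the MOM acetal and methyl ethers are inert, and the step comes before the prenyl alkene exists, so no alkene selectivity is needed.

**Step 7**
Reactants: 11 4-[2-(3,5-dimethoxyphenyl)ethyl]-3-methoxy-2-(methoxymethoxy)phenol; 12 1-bromo-3-methylbut-2-ene (prenyl bromide)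
Product: 14 4-{2-[3,5-dimethoxy-4-(3-methylbut-2-en-1-yl)phenyl]ethyl}-3-methoxy-2-(methoxymethoxy)phenol, via dilithiated bibenzyl 13 (not isolated)
Conditions: n-BuLi (2.1 equiv), THF, 0 °C to rt, 2 h; then 12 (1.1 equiv), −78 to 0 °C; aq NH4Cl
Reagents that add atoms: none
Why: Directed ortho-metalation followed by SN2 alkylation, in which the first equivalent of base makes the lithium phenoxide that shuts ring B off from lithiation (the 3'-OMOM group has no ortho hydrogen), the second removes the ring A proton flanked by both methoxy groups, and the aryllithium attacks the primary carbon of 12 far faster than a lithium phenoxide does in cold THF.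

**Step 8**
Reactants: 14 4-{2-[3,5-dimethoxy-4-(3-methylbut-2-en-1-yl)phenyl]ethyl}-3-methoxy-2-(methoxymethoxy)phenol
Product: 15 4-{2-[3,5-dimethoxy-4-(3-methylbut-2-en-1-yl)phenyl]ethyl}-3-methoxy-2-(methoxymethoxy)phenyl acetate
Conditions: Ac2O (1.3 equiv), pyridine (3 equiv), CH2Cl2, 0 °C to rt
Reagents that add atoms: acetic anhydride, CC(=O)OC(C)=O
Why: Base-mediated O-acylation of the only free hydroxyl fixes the acetate at the 4'-oxygen without ambiguity, and the MOM and prenyl groups are inert.

**Step 9**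
Reactants: 15 4-{2-[3,5-dimethoxy-4-(3-methylbut-2-en-1-yl)phenyl]ethyl}-3-methoxy-2-(methoxymethoxy)phenyl acetate
Product: 16 4-{2-[3,5-dimethoxy-4-(3-methylbut-2-en-1-yl)phenyl]ethyl}-2-hydroxy-3-methoxyphenyl acetate (target)
Conditions: NaHSO4·SiO2 (cat.), undried CH2Cl2, rt, 1–3 h
Reagents that add atoms: none
Why: Acid-catalysed acetal hydrolysis on a mild solid acid in an aprotic solvent removes the phenolic MOM group without an alcohol that could transesterify the aryl acetate, without base that could trigger a 1,2-acyl shift, and without acid strong enough to protonate the prenyl alkene, which has only OMe neighbours and so cannot cyclise.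

**Compound list**
1 | 2,3,4-trihydroxybenzaldehyde | O=Cc1ccc(O)c(O)c1O | starting material
2 | 4-(benzyloxy)-2,3-dihydroxybenzaldehyde | O=Cc1ccc(OCc2ccccc2)c(O)c1O | intermediate
3 | disodium 4-(benzyloxy)-3-formylbenzene-1,2-diolate, the dianion of 2 (not isolated) | [Na+].[Na+].O=Cc1ccc(OCc2ccccc2)c([O-])c1[O-] | intermediate
4 | 4-(benzyloxy)-2-hydroxy-3-(methoxymethoxy)benzaldehyde | O=Cc1ccc(OCc2ccccc2)c(OCOC)c1O | intermediate
5 | 4-(benzyloxy)-2-methoxy-3-(methoxymethoxy)benzaldehyde | O=Cc1ccc(OCc2ccccc2)c(OCOC)c1OC | intermediate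
6 | (3,5-dimethoxyphenyl)acetic acid | COc1cc(CC(=O)O)cc(OC)c1 | starting material
7 | dilithium enediolate of 6 (not isolated) | COc1cc(C=C(O[Li])O[Li])cc(OC)c1 | intermediate
8 | 3-[4-(benzyloxy)-2-methoxy-3-(methoxymethoxy)phenyl]-2-(3,5-dimethoxyphenyl)-3-hydroxypropanoic acid, racemic syn/anti mixture | COc1cc(cc(OC)c1)C(C(=O)O)C(O)c1ccc(OCc2ccccc2)c(OCOC)c1OC | intermediate
9 | oxyphosphonium carboxylate betaine of 8 (not isolated) | COc1cc(cc(OC)c1)C(C(=O)[O-])C(O[P+](c1ccccc1)(c1ccccc1)c1ccccc1)c1ccc(OCc2ccccc2)c(OCOC)c1OC | intermediate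
10 | 1-(benzyloxy)-4-[(E)-2-(3,5-dimethoxyphenyl)ethenyl]-3-methoxy-2-(methoxymethoxy)benzene | COc1cc(/C=C/c2ccc(OCc3ccccc3)c(OCOC)c2OC)cc(OC)c1 | intermediate
11 | 4-[2-(3,5-dimethoxyphenyl)ethyl]-3-methoxy-2-(methoxymethoxy)phenol | COc1cc(CCc2ccc(O)c(OCOC)c2OC)cc(OC)c1 | intermediate
12 | 1-bromo-3-methylbut-2-ene (prenyl bromide) | CC(C)=CCBr | starting material
13 | C4-lithio (ring A) lithium phenoxide (ring B) of 11 (not isolated) | [Li]c1c(OC)cc(CCc2ccc(O[Li])c(OCOC)c2OC)cc1OC | intermediate
14 | 4-{2-[3,5-dimethoxy-4-(3-methylbut-2-en-1-yl)phenyl]ethyl}-3-methoxy-2-(methoxymethoxy)phenol | COc1cc(CCc2ccc(O)c(OCOC)c2OC)cc(OC)c1CC=C(C)C | intermediate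
15 | 4-{2-[3,5-dimethoxy-4-(3-methylbut-2-en-1-yl)phenyl]ethyl}-3-methoxy-2-(methoxymethoxy)phenyl acetate | COc1cc(CCc2ccc(OC(C)=O)c(OCOC)c2OC)cc(OC)c1CC=C(C)C | intermediate
16 | 4-{2-[3,5-dimethoxy-4-(3-methylbut-2-en-1-yl)phenyl]ethyl}-2-hydroxy-3-methoxyphenyl acetate | COc1cc(CCc2ccc(OC(C)=O)c(O)c2OC)cc(OC)c1CC=C(C)C | target

**Total step count:** 9. **Longest linear sequence:** 9 steps (1 to 16); compounds 6 and 12 are purchased and enter at steps 4 and 7.

**Three steps most likely to fail**

Step 2 (telling the 3-OH from the 2-OH, which also depends on the mono-benzylation in step 1). If 2-O/3-O mixtures or over-alkylation appear, the fallback sets out again from 1. Heating 1 with Ph2CCl2 in Ph2O at 170 °C ties up the 3,4-diol and leaves the chelated 2-OH free, giving 4-hydroxy-2,2-diphenyl-1,3-benzodioxole-5-carbaldehyde F1. MeI and K2CO3 in DMF give 4-methoxy-2,2-diphenyl-1,3-benzodioxole-5-carbaldehyde F2. Refluxing AcOH–H2O (4:1) releases 3,4-dihydroxy-2-methoxybenzaldehyde F3. BnBr and NaHCO3 in DMF at 40 °C alkylate the para-OH, which is much the more acidic, to give 4-(benzyloxy)-3-hydroxy-2-methoxybenzaldehyde F4. MOMCl with iPr2NEt in CH2Cl2 then gives 5, where the route is rejoined.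

Step 7 (lithiation and prenylation beside a free phenoxide). If O-prenylation, allylic transposition or sluggish lithiation intervenes, the C–C bond is made by cross-coupling instead, setting out from 11. TIPSCl and imidazole in DMF give {4-[2-(3,5-dimethoxyphenyl)ethyl]-3-methoxy-2-(methoxymethoxy)phenoxy}tri(propan-2-yl)silane F5, whose bulky silyl ether blocks the neighbouring ring B position. n-BuLi in THF at 0 °C gives the ring A C4-aryllithium of the silyl ether F6, and I2 converts it into {4-[2-(4-iodo-3,5-dimethoxyphenyl)ethyl]-3-methoxy-2-(methoxymethoxy)phenoxy}tri(propan-2-yl)silane F7. Stille coupling with tributyl(3-methylbut-2-en-1-yl)stannane and Pd(PPh3)4 in DMF at 90 °C gives the prenylated silyl ether (4-{2-[3,5-dimethoxy-4-(3-methylbut-2-en-1-yl)phenyl]ethyl}-3-methoxy-2-(methoxymethoxy)phenoxy)tri(propan-2-yl)silane F8. Bu4NF in THF at 0 °C returns the route to 14.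

Step 9 (MOM removal beside an aryl acetate and a prenyl group). If the acetate is lost or scrambled, the order of events is reversed, setting out from 14. Catalytic p-TsOH·H2O in MeOH at 40 °C, with no acetate yet present, gives the free catechol 4-{2-[3,5-dimethoxy-4-(3-methylbut-2-en-1-yl)phenyl]ethyl}-3-methoxybenzene-1,2-diol F9. This is mono-acetylated with Ac2O (1.0 equiv) and Et3N in CH2Cl2 at −20 °C to rt. The outer 4'-OH is the less hindered one. Base-mediated 1,2-acyl equilibration should also favour the isomer whose free OH sits between OMe and OAc and is hydrogen-bonded to the OMe, and that isomer is 16.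

**Further compounds**
F1 | step 2 | 4-hydroxy-2,2-diphenyl-1,3-benzodioxole-5-carbaldehyde | O=Cc1ccc2OC(c3ccccc3)(c3ccccc3)Oc2c1O
F2 | step 2 | 4-methoxy-2,2-diphenyl-1,3-benzodioxole-5-carbaldehyde | O=Cc1ccc2OC(c3ccccc3)(c3ccccc3)Oc2c1OC
F3 | step 2 | 3,4-dihydroxy-2-methoxybenzaldehyde | O=Cc1ccc(O)c(O)c1OC
F4 | step 2 | 4-(benzyloxy)-3-hydroxy-2-methoxybenzaldehyde | O=Cc1ccc(OCc2ccccc2)c(O)c1OC
F5 | step 7 | {4-[2-(3,5-dimethoxyphenyl)ethyl]-3-methoxy-2-(methoxymethoxy)phenoxy}tri(propan-2-yl)silane | COc1cc(CCc2ccc(O[Si](C(C)C)(C(C)C)C(C)C)c(OCOC)c2OC)cc(OC)c1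
F6 | step 7 | ring A C4-aryllithium of the silyl ether | [Li]c1c(OC)cc(CCc2ccc(O[Si](C(C)C)(C(C)C)C(C)C)c(OCOC)c2OC)cc1OC
F7 | step 7 | {4-[2-(4-iodo-3,5-dimethoxyphenyl)ethyl]-3-methoxy-2-(methoxymethoxy)phenoxy}tri(propan-2-yl)silane | COc1cc(CCc2ccc(O[Si](C(C)C)(C(C)C)C(C)C)c(OCOC)c2OC)cc(OC)c1I
F8 | step 7 | (4-{2-[3,5-dimethoxy-4-(3-methylbut-2-en-1-yl)phenyl]ethyl}-3-methoxy-2-(methoxymethoxy)phenoxy)tri(propan-2-yl)silane | COc1cc(CCc2ccc(O[Si](C(C)C)(C(C)C)C(C)C)c(OCOC)c2OC)cc(OC)c1CC=C(C)C
F9 | step 9 | 4-{2-[3,5-dimethoxy-4-(3-methylbut-2-en-1-yl)phenyl]ethyl}-3-methoxybenzene-1,2-diol | COc1cc(CCc2ccc(O)c(O)c2OC)cc(OC)c1CC=C(C)C
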